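The readings are simulated for substances that don't exist; the scatter is artificial.

Amounts first: X enters in 4 equal portions, 50 min apart, the last at 2.50 h, and the earlier runs theta and eta give X and Z as percentages of the whole charge.

common to all: X 0.050 M (in portions, 4)

|  | Q | remark | time |
|---|---|---|---|
| theta | 0.0025 mol% | run made earlier; portions every 50 min |  |
| eta | 0.0063 mol% | run made earlier; portions every 50 min |  |
| ash | 0.003 mol% | the portions of X follow each other after 50 min, the first at the start | 10 h |
| alder | 0.004 mol% | the portions of X follow each other after 50 min, the first at the start | 10 h |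
| cedar | 0.006 mol% | the portions of X follow each other after 50 min, the first at the start | 10 h |
| larch | 0.01 mol% | the portions of X follow each other after 50 min, the first at the start | 10 h |

- theta (time / h: Z / %, X / %): 0.417: 3.8, 21.4; 0.833: 6.0, 19.6; 1.33: 14.6, 33.3; 2.50: 31.8, 35.4; 5.00: 44.1, 21.6
- eta (time / h: Z / %, X / %): 0.417: 6.8, 19.1; 1.33: 23.8, 23.4; 2.50: 42.1, 18.9; 4.00: 54.7, 14.8; 5.00: 45.8, 10.1

(each reading ± 0.5 percentage points)

- "hardly changes" means that all values lie within two and a half points (for a concentration: within two and a half percent of the largest)

1. amount of Z at the end, in percent of the X charged for ash, alder, cedar, larch, in this order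
2. the course of these numbers from the first flask to the last (rises all the way / falls, then rises / hardly changes / falls all the way / rises, then falls)

The main step by itself turns X into Z, so X + Z should equal what has been charged. Early on it does: in theta at 0.417 h the sum is 25.2 %, against 25.0 % charged. With more Q, Z appears earlier: at 2.50 h eta holds 42.1 % of Z and theta 31.8 %.

One more process shows up later. In eta no portion enters between 4.00 h and 5.00 h, yet the sum drops from 69.5 % to 55.9 %. Divided by the mean Z and the time, that loss is 0.271 h⁻¹. Theta, with its lower loading of Q, gives 0.279 h⁻¹ from 2.50 h to 5.00 h, counting the last portion. So the loss reads as first order in Z, with little trace of Q. From the eta value, 2.56 h is the read half-life of Z, the time in which a stock of Z halves while none is made. On that reading, a stock of Z standing at the last portion is reckoned to shrink by the end to 13.1 % of itself.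

Now the difference between flasks. At 5.00 h theta and eta differ by 1.7 percentage points in Z but by 12 points in X. On the same reading, Z made midway through the remaining hours is reckoned to keep 50.8 % of itself, so that extra X is reckoned at 5.8 points of Z at the end if it turns completely, and less as far as it stays X. My own reckoning therefore expects Z at the end to fall with loading, by an amount near the margin, and it gives no row.

The forecast gave 17.6 %, 16.8 %, 15.8 % and 14.9 %, course: falls all the way. Its ground: “Slow flasks form Z later, so more survives.”

The flasks give 20.8 %, 20.1 %, 19.3 % and 18.4 %, a spread of 2.4 points, so the course is: hardly changes.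

    Z ⇌ J (K = 24.0, k = 0.00390 min⁻¹)
    X + Q → Z + Q, rate k2*[X]^2*[Q]/(1 + ([X]/Kh2)^2) (43.0 mM, k = 4.30 × 10⁵ M⁻² min⁻¹)
    Q + Z → D (k = 0.0580 M⁻¹ min⁻¹)

In ash at 10.0 h, the forward half-life of Z into J, 3.0 h, is shorter than the 10 h of the run, and Z, each step taken net, is made at 0.198 of the rate at which it is used up. The 7.50 h after the last portion span 2.93 of the half-lives 2.56 h read from eta, and across them Z goes from 34.6 % to 20.8 % in ash and from 46.5 % to 18.4 % in larch.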